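Split the reagent before anything else: it is shared between two mirror-image substrates.

all flasks: left-handed substrate 0.56 M; right-handed substrate 0.56 M; free catalyst 0.1 mol%; precatalyst 0.21 mol%
- oak: reagent 0.24 equiv; run made earlier
- birch: reagent 1.1 equiv; run made earlier
- ash: reagent 4.1 equiv; run made earlier
- autumn: reagent 0.250 equiv; time 8.0 h
- dawn: reagent 0.500 equiv; time 8.0 h
- dusk: reagent 1.00 equiv; time 8.0 h
- summer: reagent 2.00 equiv; time 8.0 h
- spring: reagent 4.00 equiv; time 8.0 h

| run | time / h | left-handed product / % | left-handed substrate / % |
|---|---|---|---|
| oak | 1.50 | 9.2 | 42.3 |
| oak | 3.00 | 8.6 | 42.5 |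
| oak | 5.00 | 8.7 | 43.2 |
| oak | 6.00 | 8.5 | 43.6 |
| oak | 8.00 | 8.2 | 43.6 |
| birch | 1.50 | 34.2 | 16.7 |
| birch | 3.00 | 35.4 | 18.4 |
| birch | 5.00 | 35.8 | 19.7 |
| birch | 6.00 | 35.2 | 21.0 |
| birch | 8.00 | 35.4 | 21.3 |
| ash | 0.667 | 50.0 | 0.1 |
| ash | 1.33 | 50.3 | 0 |
| ash | 2.50 | 50.5 | 0 |
| ash | 4.00 | 50.0 | 0.3 |
| ash | 8.00 | 50.6 | 0.1 |

(standard deviation of a reading: 0.3 percentage points)

- free catalyst is single-handed; left-handed substrate and right-handed substrate are mirror images of each other, charged as a racemate, each of them at the stated concentration
- "hardly changes" means that all values lie within two and a half points (for a concentration: within two and a half percent of the largest)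

- amount of left-handed product at the end, in percent of the left-handed substrate and right-handed substrate together charged for autumn, dawn, dusk, summer, spring, in this order
- how that number moves from the first to the last of them (hardly changes / rises, then falls / falls, then rises / falls all the way / rises all the way)

I assumed each substrate was used in proportion to its own amount. I called x the part of a substrate's charge consumed, with the left-handed and right-handed parts x_L and x_R. Then (1 − x_L) equals (1 − x_R) raised to the power s, the selectivity factor: the left-handed substrate's rate over the right-handed one's, at equal amounts.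

In birch, left-handed product averaged 35.2 %, with readings between 34.2 % and 35.8 %, while left-handed substrate climbed from 16.7 % to 21.3 %. I counted the 1.1 equiv of reagent as turned into product, so right-handed product, which was not read, was 19.8 %. That gave a reading of s = 2.41.

With e the equivalents of reagent, x_L + x_R = e. The curve therefore started with a slope of s/(s + 1), or 35.3 % of the total charge per equivalent. The small thing is the bend: from x_L I subtracted e squared times s(s − 1), over 2(s + 1) cubed.

My reckoning gave 8.71 % for autumn, 17.1 % for dawn and 33.2 % for dusk. I put the knee at 2.00 equiv, where the reagent matched both substrates together. For the level I took ash's mean reading, 50.3 %. Birch's creeping left-handed substrate suggested the knee would stand slightly above that level.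

The forecast gave 8.9 %, 17.2 %, 32.8 %, 52.5 % and 50.3 %, with the shape "rises, then falls". On the knee it said: “At 2.00 equiv the reagent exactly matches the substrate, so the second-order tail is slow.” My dusk figure stood higher than its 32.8 %.

The flasks gave 8.74 %, 17.2 %, 32.7 %, 52.9 % and 50.3 %, and the shape was "rises, then falls".

    reagent + free catalyst + left-handed substrate → free catalyst + left-handed product (k = 15000 M⁻² h⁻¹)
    reagent + free catalyst + right-handed substrate → free catalyst + right-handed product (k = 6100 M⁻² h⁻¹)
    left-handed substrate + racemization catalyst ⇌ right-handed substrate + racemization catalyst, rate k3*[racemization catalyst]*[left-handed substrate] forward; the back reaction follows from the equilibrium constant (k = 160 M⁻¹ h⁻¹)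
    2 free catalyst ⇌ resting dimer, settled at all times (K = 630 M⁻¹)
    precatalyst → racemization catalyst (k = 0.380 h⁻¹)

Resting dimer held 32.3 % of the catalyst charged in autumn at 8.00 h, yet that pairing moved the shown readings by a root mean square of 0.59 of the scatter. Put through s, dawn's right-handed product of 7.84 % gave 16.9 % of left-handed product, against the 17.2 % found. Summer's right-handed product of 43.6 % gave 49.7 %, and summer stood at 52.9 %, which was 3.2 percentage points higher.

The runs are calculated for an exercise.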